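**Assumption:** the target SMILES has no stereocentres or stereo-descriptors, so it is treated as achiral. The hindered aryl–indole axis is unspecified and not controlled, and the only stereocentre in the route (in compound 8, racemic) is destroyed in step 5.

## Retrosynthetic overview

1. Target 12 ⇐ N‑desulfonylation of 11. The hindered aryl–C3(indole) bond of 11 ⇐ quinone monoketal 10 + free 2‑(1,1‑dimethylallyl)indole 2, by metal‑free conjugate addition and re‑aromatisation (no cross‑coupling).
2. 10 ⇐ phenol 9 by oxidative dearomatisation; the ketal carbon returns as OMe and the carbonyl as the single free OH, so the 3 × OMe / 1 × OH pattern is never a selectivity problem.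
3. The central benzene ring of 9 is built, not bought: Moore ring expansion (4π opening / 6π closure) of 4‑alkenyl‑4‑methoxycyclobutenone 8.
4. 8 ⇐ dimethyl squarate 6 + 3‑lithio‑N‑sulfonylindole (from 5) + (Z)‑2‑methoxyvinyllithium (from 4) + MeOTf.
5. Ring order: both indole bicycles are pre‑formed (2 by reverse prenylation of indole); the squarate cyclobutene is expanded to the central benzene ring in step 5.

## Route

**Step 1**
Reactants: 1, 1H‑indole
Product: 2, 2‑(2‑methylbut‑3‑en‑2‑yl)‑1H‑indole
Conditions: t‑BuOCl, Et3N, THF, –78 °C; then prenyl‑9‑BBN (made in situ from 9‑BBN‑H + 3‑methylbuta‑1,2‑diene), –78 °C → rt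
Reagents that add atoms: B‑prenyl‑9‑BBN, CC(C)=CCB1C2CCCC1CCC2
Why: Danishefsky reverse prenylation: the 3‑chloroindolenine is allylborated at C2 with allylic transposition (six‑membered SE2′ transition state), and loss of HCl re‑aromatises.

**Step 2**
Reactants: 3, methyl vinyl ether
Product: 4, (Z)‑1‑bromo‑2‑methoxyethene
Conditions: Br2, pentane, –78 °C; then PhNEt2, 95 °C, distil
Reagents that add atoms: bromine, BrBr
Why: Bromine addition to the enol ether followed by dehydrobromination of the α‑bromo ether, the standard preparation of (Z)‑2‑alkoxyvinyl bromides (minor E isomer converges later).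

**Step 3**
Reactants: 5, 3‑bromo‑1‑(phenylsulfonyl)‑1H‑indole; 6, dimethyl squarate
Product: 7, 3‑methoxy‑4‑[1‑(phenylsulfonyl)‑1H‑indol‑3‑yl]cyclobut‑3‑ene‑1,2‑dione
Conditions: 5, t‑BuLi (2 equiv), THF, –100 °C; cannulate into 6, –78 °C; TFAA, –78 → 0 °C; aq. NaHCO3
Reagents that add atoms: water, O (supplies the new C=O oxygen on work‑up)
Why: Liebeskind–Moore squarate arylation: 1,2‑addition of the 3‑lithioindole (kept at –100 °C to prevent 3→2 lithium migration), then TFAA‑induced ionisation and hydrolysis of the vinylogous ester gives the 3‑aryl‑4‑methoxycyclobutenedione.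

**Step 4**
Reactants: 7; 4, (Z)‑1‑bromo‑2‑methoxyethene
Product: 8, (±)‑3,4‑dimethoxy‑4‑[(Z)‑2‑methoxyethenyl]‑2‑[1‑(phenylsulfonyl)‑1H‑indol‑3‑yl]cyclobut‑2‑en‑1‑one
Conditions: 4, t‑BuLi (2 equiv), Et2O/THF, –78 °C; add 7, –78 °C; MeOTf, –78 → –20 °C; aq. NaHCO3; Et3N‑deactivated SiO2
Reagents that add atoms: methyl triflate, COS(=O)(=O)C(F)(F)F
Why: Br–Li exchange then Moore‑type 1,2‑addition to the more electrophilic carbonyl (the one that is not a vinylogous ester, next to C–OMe; the N‑sulfonyl group keeps the indolyl from acting as a competing vinylogous‑amide donor), with in‑situ O‑methylation of the alkoxide; the new quaternary centre is racemic and is destroyed in step 5.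

**Step 5**
Reactants: 8
Product: 9, 3,4,6‑trimethoxy‑2‑[1‑(phenylsulfonyl)‑1H‑indol‑3‑yl]phenol
Conditions: PhMe (0.01 M), 110 °C, Ar
Reagents that add atoms: none
Why: Moore rearrangement: conrotatory 4π opening (OMe outward, vinyl inward) gives a dienylketene, 6π electrocyclisation and tautomerisation give the benzene ring, and the ketene carbonyl becomes the only free OH, ortho to the indolyl group.

**Step 6**
Reactants: 9
Product: 10, 3,4,4,6‑tetramethoxy‑2‑[1‑(phenylsulfonyl)‑1H‑indol‑3‑yl]cyclohexa‑2,5‑dien‑1‑one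
Conditions: PhI(OAc)2, MeOH, 0 °C; NaHCO3
Reagents that add atoms: methanol, CO
Why: Hypervalent‑iodine oxidative dearomatisation of a p‑methoxyphenol to the p‑quinone monoketal (any o‑ketal isomer would give the same product in step 7).

**Step 7**
Reactants: 10; 2, 2‑(2‑methylbut‑3‑en‑2‑yl)‑1H‑indole
Product: 11, 2,4,5‑trimethoxy‑3‑[2‑(2‑methylbut‑3‑en‑2‑yl)‑1H‑indol‑3‑yl]‑6‑[1‑(phenylsulfonyl)‑1H‑indol‑3‑yl]phenol
Conditions: 2 (1.3 equiv), Sc(OTf)3 (10 mol %), 4 Å MS, CH2Cl2, –20 °C → rt
Reagents that add atoms: none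
Why: Proposed new method: ketalisation removes the vinylogous‑ester deactivation present in the parent quinone, so C5 (the only unsubstituted ring carbon, β to the C1 carbonyl) is a Michael acceptor; Lewis‑acid‑activated Friedel–Crafts attack by indole C3 followed by irreversible loss of MeOH from the ketal re‑aromatises (ipso adducts are reversible or reach the same product by 1,2‑shift); the closest known reactions are acid‑promoted additions of 2‑substituted indoles to benzoquinones and Michael addition/aromatisation of quinone monoketals.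

**Step 8**
Reactants: 11
Product: 12, asterriquinol I, 6‑(1H‑indol‑3‑yl)‑2,4,5‑trimethoxy‑3‑[2‑(2‑methylbut‑3‑en‑2‑yl)‑1H‑indol‑3‑yl]phenol
Conditions: Cs2CO3, THF/MeOH 2:1, 50 °C, Ar (degassed)
Reagents that add atoms: none
Why: Base‑mediated N‑desulfonylation of the indole (methoxide attack at sulfur); aryl methyl ethers, the phenol and the terminal alkene are inert.

## Compound list

1 | 1H‑indole | c1ccc2[nH]ccc2c1 | starting material
2 | 2‑(2‑methylbut‑3‑en‑2‑yl)‑1H‑indole | C=CC(C)(C)c1cc2ccccc2[nH]1 | intermediate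
3 | methyl vinyl ether | COC=C | starting material
4 | (Z)‑1‑bromo‑2‑methoxyethene | CO/C=C\Br | intermediate
5 | 3‑bromo‑1‑(phenylsulfonyl)‑1H‑indole | Brc1cn(S(=O)(=O)c2ccccc2)c2ccccc12 | starting material
6 | dimethyl squarate (3,4‑dimethoxycyclobut‑3‑ene‑1,2‑dione) | COC1=C(OC)C(=O)C1=O | starting material
7 | 3‑methoxy‑4‑[1‑(phenylsulfonyl)‑1H‑indol‑3‑yl]cyclobut‑3‑ene‑1,2‑dione | COC1=C(c2cn(S(=O)(=O)c3ccccc3)c3ccccc23)C(=O)C1=O | intermediate
8 | (±)‑3,4‑dimethoxy‑4‑[(Z)‑2‑methoxyethenyl]‑2‑[1‑(phenylsulfonyl)‑1H‑indol‑3‑yl]cyclobut‑2‑en‑1‑one | COC1=C(c2cn(S(=O)(=O)c3ccccc3)c3ccccc23)C(=O)C1(OC)/C=C\OC | intermediate (racemic)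
9 | 3,4,6‑trimethoxy‑2‑[1‑(phenylsulfonyl)‑1H‑indol‑3‑yl]phenol | COc1cc(OC)c(OC)c(-c2cn(S(=O)(=O)c3ccccc3)c3ccccc23)c1O | intermediate
10 | 3,4,4,6‑tetramethoxy‑2‑[1‑(phenylsulfonyl)‑1H‑indol‑3‑yl]cyclohexa‑2,5‑dien‑1‑one | COC1=CC(OC)(OC)C(OC)=C(c2cn(S(=O)(=O)c3ccccc3)c3ccccc23)C1=O | intermediate
11 | 2,4,5‑trimethoxy‑3‑[2‑(2‑methylbut‑3‑en‑2‑yl)‑1H‑indol‑3‑yl]‑6‑[1‑(phenylsulfonyl)‑1H‑indol‑3‑yl]phenol | C=CC(C)(C)c1[nH]c2ccccc2c1-c1c(OC)c(O)c(-c2cn(S(=O)(=O)c3ccccc3)c3ccccc23)c(OC)c1OC | intermediate
12 | asterriquinol I | C=CC(C)(C)c1[nH]c2ccccc2c1-c1c(OC)c(O)c(-c2c[nH]c3ccccc23)c(OC)c1OC | target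

## Summary

Total steps: 8. Longest linear sequence: 6 (steps 3 → 8, from 5 and 6); steps 1 and 2 are single‑step side branches.

Three steps most likely to fail, each with a fallback that changes the approach:

1. **Step 7** (quinone‑monoketal arylation with the hindered indole; risks are ketal ionisation or hydrolysis to the unreactive quinone and the reduced electrophilicity of the α‑methoxy enone). Fallback: build the reverse‑prenylated indole ring on the arene instead. MOM‑protect phenol 9, iodinate the single aryl C–H with NIS, then run a Cacchi aminopalladation/reductive‑elimination annulation with N‑[2‑(3,3‑dimethylpent‑4‑en‑1‑ynyl)phenyl]trifluoroacetamide, and deprotect.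
2. **Step 4** (regio‑ and chemoselective vinyllithium addition, alkoxide methylation, and an acid‑labile β‑alkoxyvinyl carbinol ether product). Fallback: drop the squarate construction of 9 and start from 2,4,5‑trimethoxyphenol. O‑Allylation, ortho‑specific aromatic Claisen rearrangement, ozonolysis to the arylacetaldehyde and Fischer indolisation with phenylhydrazine build the indol‑3‑yl ring on the pre‑formed arene; N‑sulfonylate and rejoin at step 6.
3. **Step 1** (reverse prenylation of a 3‑unsubstituted indole; the chloroindolenine can tautomerise to 3‑chloroindole or oligomerise). Fallback: Houlihan‑modified Madelung synthesis. Acylate o‑toluidine with 2,2‑dimethylbut‑3‑enoyl chloride, then cyclise with n‑BuLi (3 equiv) in THF, which forms the indole ring with the quaternary carbon already in place.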